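Thursday's run, with 11 mM of substrate and 0.83 mol% of free catalyst, is where I start for the quick number you want on Saturday's flask.

in all of them: substrate 11 mM
- Saturday's: free catalyst 0.55 mol%; the very flask that is asked about, followed so far
- Thursday's: free catalyst 0.83 mol%; run made earlier
- flask: free catalyst 0.55 mol%; time 10 h

Saturday's run (percent of the substrate charged)

| time / min | substrate / % | product / % |
|---|---|---|
| 6.00 | 99.0 | 1.0 |
| 15.0 | 97.7 | 2.7 |
| 30.0 | 95.3 | 4.6 |
| 50.0 | 92.5 | 6.8 |
| 60.0 | 91.5 | 8.7 |
| 80.0 | 89.1 | 10.9 |
| 120 | 85.4 | 15.2 |

Thursday's run (percent of the substrate charged)

| time / h | substrate / % | product / % |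
|---|---|---|
| 0.500 | 92.9 | 6.4 |
| 1.50 | 82.6 | 17.1 |
| 3.00 | 71.9 | 28.3 |
| 4.00 | 67.0 | 32.8 |
| 6.00 | 61.8 | 38.9 |
| 8.00 | 58.0 | 41.8 |
| 10.0 | 56.2 | 43.0 |

(readings scatter by 0.3 percentage points)

- why nothing more happens at 10 h, or that something still does (forward and back rates have come level / no working catalyst is left / it is still moving / all of the substrate has reacted)
- conversion of substrate at 10 h
- amount of product at 10 h, in percent of the substrate charged

- steps that have been proposed: substrate + free catalyst <-> catalyst intermediate; catalyst intermediate -> free catalyst + product; free catalyst + product -> spent catalyst A; free catalyst -> spent catalyst B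
- the reaction counts as stopped when no species that holds the substrate changes by six tenths of a point or more over the second half of the time

I treat both runs as pseudo-first-order in c(substrate), with a rate proportional to the catalyst charged. After 30.0 min, Saturday's ln(charged over left) reads 0.654 of Thursday's, and the catalyst charges stand at 0.663. So I carry one quantity, the reach: ln of c(substrate) charged over c(substrate) left at 10 h, scaled from Thursday's by the catalyst concentration charged, for Saturday's flask 0.382. That gives a conversion of 31.8%, and I expect about as much product, with the catalyst charged at 0.55 mol%. Thursday's substrate still fell 5.6 percentage points from 6.00 h to 10.0 h; scaled to Saturday's catalyst charge, that stretch is worth 0.0629 of reach, so I call Saturday's flask still moving.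

Your forecast says it is still moving, with conversion 31.5% and product 31%, holding that “simple first-order catalyst death dominates”. My conversion is a little higher.

The flask gives 33.0% conversion and 32.9% product, and it is still moving; its reach is 0.400 against my 0.382.

    substrate + free catalyst ⇌ catalyst intermediate (K = 15.0 L mol⁻¹, k = 34.5 L mol⁻¹ s⁻¹)
    catalyst intermediate → free catalyst + product (k = 0.0350 s⁻¹)
    free catalyst + product → spent catalyst A (k = 0.00778 L mol⁻¹ s⁻¹)
    free catalyst → spent catalyst B (k = 5.64 × 10⁻⁵ s⁻¹)

Saturday's flask stays far from full conversion mainly because the catalyst intermediate falls back to substrate and free catalyst: the same run without that undoing converts >99.9%, against 33.0%. At 44 mM of substrate and the same loading, the reach scales to 1.53, but that flask's own is 0.777, with spent catalyst A at 64.6% of the catalyst charged.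

The runs are calculated on assumed constants; scatter was added.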